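**Plan**
1. Numbering: oxolane O1, C2 (aryl), C3 (bears C9H2O), C4, C5; carbinol carbon on C4 is C7'; anisyl ring C1'–C6' (C1' on C7', oxygen on C4').
2. Cuts, in retrosynthetic order: the acetates and the C7'–H bond (back to an anisyl ketone); ring bonds C1'–C6' and C2'–C3' of the anisyl ring (C4 ethynyl ketone plus a 1-methoxy-3-silyloxybutadiene); C4–C7' (lactone enolate aldol); O1–C5 (lactone reduction, etherification); C2–C3 (auxiliary-controlled succinate aldol).
3. Enabling feature: the ring on C7' is a benzene whose only oxygen sits on C4', para to C1', and C7' can be a carbonyl carbon, so this ring maps onto an ynone (C1', C2') and a 1,3-dioxygenated diene (C3'–C6').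
4. Forward order: γ-lactone first, then the C4–C7' bond, then the oxolane, then the benzene ring by [4+2] addition and aromatisation, last the C7' carbinol and the acetates.
5. Stereochemistry: C2 and C3 from the syn-aldol of the (R)-4-benzyloxazolidinone succinate; C4 from attack on the lactone enolate anti to the C3 substituent; C7' from Felkin–Anh hydride addition to the aryl ketone.

Key step: step 11

Remark (assumption on the chemistry): the propargylic carbinol carbon made in step 7 and the methoxy-bearing sp3 carbon of cycloadduct 20 form without control and are drawn without descriptor; both are removed later (steps 10 and 11). TIPS = triisopropylsilyl, TBDPS = tert-butyldiphenylsilyl.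

**Route**

Step 1
Reactants: 1 4-hydroxybenzaldehyde
Product: 2 4-(triisopropylsilyloxy)benzaldehyde
Conditions: TIPSCl, imidazole, DMF, 0 °C → rt
Reagents that add atoms: triisopropylsilyl chloride, CC(C)[Si](Cl)(C(C)C)C(C)C
Why: Imidazole-promoted O-silylation of the phenol, the only nucleophilic site, gives an aryl silyl ether that tolerates the enolate, hydride and mild base steps ahead.

Step 2
Reactants: 3 (R)-4-benzyl-1,3-oxazolidin-2-one; 4 methyl 4-chloro-4-oxobutanoate
Product: 5 methyl 4-[(4R)-4-benzyl-2-oxo-1,3-oxazolidin-3-yl]-4-oxobutanoate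
Conditions: n-BuLi, THF, −78 °C; then 4, −78 → 0 °C
Reagents that add atoms: none
Why: N-acylation of the lithiated oxazolidinone by the acid chloride is the standard way to load the auxiliary and is faster than any attack on the methyl ester.

Step 3
Reactants: 5 methyl 4-[(4R)-4-benzyl-2-oxo-1,3-oxazolidin-3-yl]-4-oxobutanoate; 2 4-(triisopropylsilyloxy)benzaldehyde
Product: 7 (4R)-4-benzyl-3-{[(2R,3R)-5-oxo-2-[4-(triisopropylsilyloxy)phenyl]oxolan-3-yl]carbonyl}-1,3-oxazolidin-2-one (trans lactone), via open-chain syn-aldol hydroxy ester 6 (not isolated)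
Conditions: Bu2BOTf, i-Pr2NEt, CH2Cl2, 0 °C; 2, −78 → 0 °C; pH 7 buffer, MeOH, H2O2, 0 °C; then PPTS (cat.), CH2Cl2, rt
Reagents that add atoms: none
Why: Evans boron syn-aldol: the Z-boron enolate formed at the imide α-carbon reacts through a chair transition state on the face away from the benzyl group of the (R)-auxiliary, which sets both new centres as R,R (syn), and the new hydroxyl then closes onto the methyl ester (5-exo-trig) to give the 2,3-trans lactone.

Step 4
Reactants: 7 trans lactone imide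
Product: 9 (2R,3R)-5-oxo-2-[4-(triisopropylsilyloxy)phenyl]oxolane-3-carboxylic acid, via lithium percarboxylate 8 (not isolated)
Conditions: LiOH, H2O2, THF/H2O (3:1), 0 °C; Na2SO3 aq; HCl to pH 2
Reagents that add atoms: hydrogen peroxide, OO
Why: Hydroperoxide hydrolysis of the N-acyl oxazolidinone attacks the exocyclic carbonyl selectively, sulfite reduces the peracid, and any lactone opened by hydroxide recloses on acidification without touching either stereocentre.

Step 5
Reactants: 9 (2R,3R)-5-oxo-2-[4-(triisopropylsilyloxy)phenyl]oxolane-3-carboxylic acid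
Product: 10 (4S,5R)-4-(hydroxymethyl)-5-[4-(triisopropylsilyloxy)phenyl]oxolan-2-one
Conditions: BH3·SMe2, THF, 0 °C → rt; MeOH
Reagents that add atoms: none
Why: Borane reduces a carboxylic acid through its acyloxyborane much faster than it reduces a lactone, and the non-basic medium prevents translactonisation of the new primary alcohol.

Step 6
Reactants: 10 (4S,5R)-4-(hydroxymethyl)-5-[4-(triisopropylsilyloxy)phenyl]oxolan-2-one
Product: 11 (4S,5R)-4-[(tert-butyldiphenylsilyloxy)methyl]-5-[4-(triisopropylsilyloxy)phenyl]oxolan-2-one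
Conditions: TBDPSCl, imidazole, DMF, rt
Reagents that add atoms: tert-butyl(chloro)diphenylsilane, CC(C)(C)[Si](Cl)(c1ccccc1)c1ccccc1
Why: Silylation of the primary alcohol gives a bulky ether that resists silyl migration and the dilute acid of step 11, and it shields one face of the lactone for step 7.

Step 7
Reactants: 11 (4S,5R)-4-[(tert-butyldiphenylsilyloxy)methyl]-5-[4-(triisopropylsilyloxy)phenyl]oxolan-2-one; 12 3-(trimethylsilyl)prop-2-ynal
Product: 13 (3S,4S,5R)-4-[(tert-butyldiphenylsilyloxy)methyl]-3-[1-hydroxy-3-(trimethylsilyl)prop-2-yn-1-yl]-5-[4-(triisopropylsilyloxy)phenyl]oxolan-2-one (carbinol epimers)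
Conditions: LiN(SiMe3)2, THF, −78 °C; 12, −78 °C; AcOH, −78 °C
Reagents that add atoms: none
Why: Lithium enolate aldol addition: the enolate of the β-substituted γ-lactone adds 1,2 to the ynal on the face anti to the silyloxymethyl group, which sets the 3,4-trans relationship (future C3/C4 of the oxolane), and the cold acidic quench prevents retro-aldol.

Step 8
Reactants: 13 aldol lactone
Product: 15 (1R,2S,3R)-2-[(tert-butyldiphenylsilyloxy)methyl]-3-(hydroxymethyl)-1-[4-(triisopropylsilyloxy)phenyl]hex-5-yne-1,4-diol, via C-silylated triol 14 (not isolated)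
Conditions: LiBH4, THF, 0 °C → rt; then MeOH, K2CO3 (0.2 equiv), 0 °C
Reagents that add atoms: none
Why: LiBH4 reduces the lactone to the 1,4-diol without touching the alkyne or the silyl ethers, and brief base-catalysed methanolysis then cleaves the alkynyl C–Si bond, which is far more labile than the hindered aryl and alkyl silyl ethers.

Step 9
Reactants: 15 terminal alkyne triol
Product: 17 1-[(2R,3S,4R)-3-[(tert-butyldiphenylsilyloxy)methyl]-2-[4-(triisopropylsilyloxy)phenyl]oxolan-4-yl]prop-2-yn-1-ol (carbinol epimers), via primary tosylate 16 (not isolated)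
Conditions: TsCl (1.1 equiv), pyridine, 0 → 40 °C
Reagents that add atoms: none
Why: Sulfonylation should occur at the single primary hydroxyl, and the benzylic hydroxyl then displaces the tosylate in a 5-exo-tet Williamson closure that forms O1–C5 with retention at C2, whereas the propargylic hydroxyl could only form an oxetane.

Step 10
Reactants: 17 oxolane propargylic alcohol
Product: 18 1-[(2R,3S,4R)-3-[(tert-butyldiphenylsilyloxy)methyl]-2-[4-(triisopropylsilyloxy)phenyl]oxolan-4-yl]prop-2-yn-1-one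
Conditions: Dess–Martin periodinane, CH2Cl2, 0 °C → rt
Reagents that add atoms: none
Why: Dess–Martin oxidation converts the secondary propargylic alcohol to the ynone under neutral, non-nucleophilic conditions, so the terminal ynone, the silyl ethers and the epimerisable C4 centre are not exposed to base.

Step 11
Reactants: 18 C4 ethynyl ketone; 19 (E)-1-methoxy-3-(trimethylsilyloxy)buta-1,3-diene
Product: 21 (4-hydroxyphenyl)[(2R,3S,4R)-3-[(tert-butyldiphenylsilyloxy)methyl]-2-[4-(triisopropylsilyloxy)phenyl]oxolan-4-yl]methanone, via cyclohexa-1,4-diene cycloadduct 20 (not isolated)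
Conditions: 19 (2 equiv), toluene, rt → 60 °C; then 0.1 M HCl, THF, 0 °C
Reagents that add atoms: none
Why: The electron-rich diene 19 and the electron-poor terminal ynone 18 combine in a concerted, asynchronous, normal-demand Diels–Alder reaction in which the CH2 terminus of the diene (its most nucleophilic carbon) bonds to the alkyne β-carbon and the methoxy-bearing terminus to the α-carbon, giving cyclohexa-1,4-diene 20. Dilute acid then causes 1,4-elimination of methanol and cleavage of the O–SiMe3 bond, so the new carbocycle aromatises to the para-hydroxyphenyl ketone; the closest known reaction type is the cycloaddition and aromatisation of 1-methoxy-3-silyloxybutadienes with acetylenic ketones and esters to para-hydroxyaryl carbonyl compounds. The six-membered ring closes by intermolecular suprafacial [4+2] addition that forms C1'–C6' and C2'–C3' in one event, not by cyclisation of a chain. No stereocentre is created (the methoxy-bearing sp3 carbon of 20 is lost on aromatisation), and C4, the only epimerisable centre, already holds its more stable trans arrangement. The selectivity needed is regiochemical, oxygen para to the acyl carbon, and it is secured by the matched polarisation of the 1,3-dioxygenated diene and the ynone, which is also the only dienophile present. The phenol arrives free while the C2 aryl oxygen is silylated, which lets step 12 methylate one ring only.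

Step 12
Reactants: 21 4-hydroxyphenyl ketone
Product: 22 (4-methoxyphenyl)[(2R,3S,4R)-3-[(tert-butyldiphenylsilyloxy)methyl]-2-[4-(triisopropylsilyloxy)phenyl]oxolan-4-yl]methanone
Conditions: MeI, K2CO3, acetone, rt
Reagents that add atoms: iodomethane, CI
Why: Williamson methylation of the acidic para-acyl phenol, the only free hydroxyl, proceeds under carbonate conditions too mild to cleave the aryl triisopropylsilyl ether or to enolise C4 to any lasting effect.

Step 13
Reactants: 22 anisyl ketone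
Product: 23 (S)-(4-methoxyphenyl)[(2R,3S,4R)-3-[(tert-butyldiphenylsilyloxy)methyl]-2-[4-(triisopropylsilyloxy)phenyl]oxolan-4-yl]methanol
Conditions: LiBH(s-Bu)3, THF, −78 °C; AcOH quench
Reagents that add atoms: none
Why: Felkin–Anh addition of the bulky hydride: with C3, the more substituted ring branch on C4, anti to the incoming hydride and C5 beside the carbonyl oxygen, attack should fall on the Re face and give the 7'S carbinol, and a six-membered lithium chelate through O1 would expose the same face.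

Step 14
Reactants: 23 silylated carbinol
Product: 24 4-[(2R,3S,4R)-3-(hydroxymethyl)-4-[(S)-hydroxy(4-methoxyphenyl)methyl]oxolan-2-yl]phenol
Conditions: Bu4NF, AcOH (1:1), THF, 0 °C → rt
Reagents that add atoms: none
Why: Fluoride cleaves both Si–O bonds (aryl triisopropylsilyl and primary tert-butyldiphenylsilyl) while the acetic acid buffer keeps the medium near neutral, so the electron-rich benzylic carbinol is neither ionised nor eliminated.

Step 15
Reactants: 24 phenol diol
Product: 25 [(2R,3S,4R)-4-[(S)-acetoxy(4-methoxyphenyl)methyl]-2-(4-acetoxyphenyl)oxolan-3-yl]methyl acetate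
Conditions: Ac2O, pyridine, DMAP (cat.), CH2Cl2, 0 °C → rt
Reagents that add atoms: acetic anhydride, CC(=O)OC(C)=O
Why: DMAP-catalysed acylation esterifies the phenol, the primary alcohol and the secondary benzylic alcohol alike under basic conditions that leave the C7' configuration untouched.

Step 16
Reactants: 25 triacetate
Product: 26 [(2R,3S,4R)-4-[(S)-acetoxy(4-methoxyphenyl)methyl]-2-(4-hydroxyphenyl)oxolan-3-yl]methyl acetate (target)
Conditions: pyrrolidine (1.2 equiv), CH2Cl2, 0 °C
Reagents that add atoms: none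
Why: Aminolysis is much faster at the aryl ester (phenoxide leaving group) than at the primary and secondary alkyl acetates, so a slight excess of the secondary amine in an aprotic solvent should free only the phenol.

**Compound list**
1 | 4-hydroxybenzaldehyde | O=Cc1ccc(O)cc1 | starting material
2 | 4-(triisopropylsilyloxy)benzaldehyde | O=Cc1ccc(O[Si](C(C)C)(C(C)C)C(C)C)cc1 | intermediate
3 | (R)-4-benzyl-1,3-oxazolidin-2-one | O=C1N[C@H](Cc2ccccc2)CO1 | starting material
4 | methyl 4-chloro-4-oxobutanoate | COC(=O)CCC(Cl)=O | starting material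
5 | methyl 4-[(4R)-4-benzyl-2-oxo-1,3-oxazolidin-3-yl]-4-oxobutanoate | COC(=O)CCC(=O)N1C(=O)OC[C@H]1Cc1ccccc1 | intermediate
6 | methyl (3R,4R)-3-{[(4R)-4-benzyl-2-oxo-1,3-oxazolidin-3-yl]carbonyl}-4-hydroxy-4-[4-(triisopropylsilyloxy)phenyl]butanoate | COC(=O)C[C@@H](C(=O)N1C(=O)OC[C@H]1Cc1ccccc1)[C@@H](O)c1ccc(O[Si](C(C)C)(C(C)C)C(C)C)cc1 | intermediate (not isolated)
7 | (4R)-4-benzyl-3-{[(2R,3R)-5-oxo-2-[4-(triisopropylsilyloxy)phenyl]oxolan-3-yl]carbonyl}-1,3-oxazolidin-2-one | O=C1C[C@@H](C(=O)N2C(=O)OC[C@H]2Cc2ccccc2)[C@H](c2ccc(O[Si](C(C)C)(C(C)C)C(C)C)cc2)O1 | intermediate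
8 | (2R,3R)-5-oxo-2-[4-(triisopropylsilyloxy)phenyl]oxolane-3-carboperoxoic acid (formed as its lithium salt) | O=C1C[C@@H](C(=O)OO)[C@H](c2ccc(O[Si](C(C)C)(C(C)C)C(C)C)cc2)O1 | intermediate (not isolated)
9 | (2R,3R)-5-oxo-2-[4-(triisopropylsilyloxy)phenyl]oxolane-3-carboxylic acid | O=C1C[C@@H](C(=O)O)[C@H](c2ccc(O[Si](C(C)C)(C(C)C)C(C)C)cc2)O1 | intermediate
10 | (4S,5R)-4-(hydroxymethyl)-5-[4-(triisopropylsilyloxy)phenyl]oxolan-2-one | O=C1C[C@@H](CO)[C@H](c2ccc(O[Si](C(C)C)(C(C)C)C(C)C)cc2)O1 | intermediate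
11 | (4S,5R)-4-[(tert-butyldiphenylsilyloxy)methyl]-5-[4-(triisopropylsilyloxy)phenyl]oxolan-2-one | O=C1C[C@@H](CO[Si](c2ccccc2)(c2ccccc2)C(C)(C)C)[C@H](c2ccc(O[Si](C(C)C)(C(C)C)C(C)C)cc2)O1 | intermediate
12 | 3-(trimethylsilyl)prop-2-ynal | C[Si](C)(C)C#CC=O | starting material
13 | (3S,4S,5R)-4-[(tert-butyldiphenylsilyloxy)methyl]-3-[1-hydroxy-3-(trimethylsilyl)prop-2-yn-1-yl]-5-[4-(triisopropylsilyloxy)phenyl]oxolan-2-one (carbinol epimers) | C[Si](C)(C)C#CC(O)[C@H]1C(=O)O[C@@H](c2ccc(O[Si](C(C)C)(C(C)C)C(C)C)cc2)[C@@H]1CO[Si](c1ccccc1)(c1ccccc1)C(C)(C)C | intermediate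
14 | (1R,2S,3R)-2-[(tert-butyldiphenylsilyloxy)methyl]-3-(hydroxymethyl)-1-[4-(triisopropylsilyloxy)phenyl]-6-(trimethylsilyl)hex-5-yne-1,4-diol (C4 epimers) | C[Si](C)(C)C#CC(O)[C@@H](CO)[C@@H](CO[Si](c1ccccc1)(c1ccccc1)C(C)(C)C)[C@@H](O)c1ccc(O[Si](C(C)C)(C(C)C)C(C)C)cc1 | intermediate (not isolated)
15 | (1R,2S,3R)-2-[(tert-butyldiphenylsilyloxy)methyl]-3-(hydroxymethyl)-1-[4-(triisopropylsilyloxy)phenyl]hex-5-yne-1,4-diol (C4 epimers) | C#CC(O)[C@@H](CO)[C@@H](CO[Si](c1ccccc1)(c1ccccc1)C(C)(C)C)[C@@H](O)c1ccc(O[Si](C(C)C)(C(C)C)C(C)C)cc1 | intermediate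
16 | primary 4-methylbenzenesulfonate of 15 (tosyloxy group on the CH2 at C3 of the hexyne chain) | C#CC(O)[C@@H](COS(=O)(=O)c1ccc(C)cc1)[C@@H](CO[Si](c1ccccc1)(c1ccccc1)C(C)(C)C)[C@@H](O)c1ccc(O[Si](C(C)C)(C(C)C)C(C)C)cc1 | intermediate (not isolated)
17 | 1-[(2R,3S,4R)-3-[(tert-butyldiphenylsilyloxy)methyl]-2-[4-(triisopropylsilyloxy)phenyl]oxolan-4-yl]prop-2-yn-1-ol (carbinol epimers) | C#CC(O)[C@H]1CO[C@@H](c2ccc(O[Si](C(C)C)(C(C)C)C(C)C)cc2)[C@@H]1CO[Si](c1ccccc1)(c1ccccc1)C(C)(C)C | intermediate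
18 | 1-[(2R,3S,4R)-3-[(tert-butyldiphenylsilyloxy)methyl]-2-[4-(triisopropylsilyloxy)phenyl]oxolan-4-yl]prop-2-yn-1-one | C#CC(=O)[C@H]1CO[C@@H](c2ccc(O[Si](C(C)C)(C(C)C)C(C)C)cc2)[C@@H]1CO[Si](c1ccccc1)(c1ccccc1)C(C)(C)C | intermediate
19 | (E)-1-methoxy-3-(trimethylsilyloxy)buta-1,3-diene | CO/C=C/C(=C)O[Si](C)(C)C | starting material
20 | [6-methoxy-4-(trimethylsilyloxy)cyclohexa-1,4-dien-1-yl][(2R,3S,4R)-3-[(tert-butyldiphenylsilyloxy)methyl]-2-[4-(triisopropylsilyloxy)phenyl]oxolan-4-yl]methanone (C6 epimers) | COC1C=C(O[Si](C)(C)C)CC=C1C(=O)[C@H]1CO[C@@H](c2ccc(O[Si](C(C)C)(C(C)C)C(C)C)cc2)[C@@H]1CO[Si](c1ccccc1)(c1ccccc1)C(C)(C)C | intermediate (not isolated)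
21 | (4-hydroxyphenyl)[(2R,3S,4R)-3-[(tert-butyldiphenylsilyloxy)methyl]-2-[4-(triisopropylsilyloxy)phenyl]oxolan-4-yl]methanone | Oc1ccc(C(=O)[C@H]2CO[C@@H](c3ccc(O[Si](C(C)C)(C(C)C)C(C)C)cc3)[C@@H]2CO[Si](c2ccccc2)(c2ccccc2)C(C)(C)C)cc1 | intermediate
22 | (4-methoxyphenyl)[(2R,3S,4R)-3-[(tert-butyldiphenylsilyloxy)methyl]-2-[4-(triisopropylsilyloxy)phenyl]oxolan-4-yl]methanone | COc1ccc(C(=O)[C@H]2CO[C@@H](c3ccc(O[Si](C(C)C)(C(C)C)C(C)C)cc3)[C@@H]2CO[Si](c2ccccc2)(c2ccccc2)C(C)(C)C)cc1 | intermediate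
23 | (S)-(4-methoxyphenyl)[(2R,3S,4R)-3-[(tert-butyldiphenylsilyloxy)methyl]-2-[4-(triisopropylsilyloxy)phenyl]oxolan-4-yl]methanol | COc1ccc([C@@H](O)[C@H]2CO[C@@H](c3ccc(O[Si](C(C)C)(C(C)C)C(C)C)cc3)[C@@H]2CO[Si](c2ccccc2)(c2ccccc2)C(C)(C)C)cc1 | intermediate
24 | 4-[(2R,3S,4R)-3-(hydroxymethyl)-4-[(S)-hydroxy(4-methoxyphenyl)methyl]oxolan-2-yl]phenol | COc1ccc([C@@H](O)[C@H]2CO[C@@H](c3ccc(O)cc3)[C@@H]2CO)cc1 | intermediate
25 | [(2R,3S,4R)-4-[(S)-acetoxy(4-methoxyphenyl)methyl]-2-(4-acetoxyphenyl)oxolan-3-yl]methyl acetate | COc1ccc([C@@H](OC(C)=O)[C@H]2CO[C@@H](c3ccc(OC(C)=O)cc3)[C@@H]2COC(C)=O)cc1 | intermediate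
26 | [(2R,3S,4R)-4-[(S)-acetoxy(4-methoxyphenyl)methyl]-2-(4-hydroxyphenyl)oxolan-3-yl]methyl acetate | COc1ccc([C@@H](OC(C)=O)[C@H]2CO[C@@H](c3ccc(O)cc3)[C@@H]2COC(C)=O)cc1 | target

**Count and risks**
Total steps: 16. Longest linear sequence: 15 steps (step 1 or step 2, then steps 3–16).

Steps most likely to fail:

Step 13. The hydride may be delivered with poor or reversed facial selectivity, because the two ring branches on C4 differ only moderately in size and the Felkin preference may be weak. The fallback replaces substrate control by catalyst control. It sets out from 22 and returns at 23. Ketone 22 would be reduced with BH3·SMe2 in toluene at −20 °C in the presence of tetrahydro-1-methyl-3,3-diphenyl-1H,3H-pyrrolo[1,2-c][1,3,2]oxazaborole, its handedness chosen for the required face (Corey–Bakshi–Shibata reduction). With the anisyl group as the large substituent, the catalyst has to deliver hydride to the Re face, the same sense as the substrate bias, to give the 7'S carbinol. No new compound arises (F0).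

Step 11. The terminal ynone may oligomerise, or suffer conjugate addition and loss of the ring alkoxide, faster than it undergoes cycloaddition at the temperature the diene needs. The fallback keeps the same two ring bonds but uses a stable alkyne equivalent. It sets out from 18 and returns at 21. Freshly made 18 would be trapped at 0 °C with thiophenol and a catalytic amount of Et3N in CH2Cl2 to give the (E)-β-phenylsulfanyl enone F1. Oxidation with one equivalent of mCPBA at −78 °C should give the β-phenylsulfinyl enone F2. Heating F2 with diene 19 in toluene at 110 °C should give, with the regiochemistry set by the carbonyl group, the sulfinyl cyclohexene cycloadduct F3, which is not isolated. F3 loses benzenesulfenic acid by thermal syn-elimination and, on dilute acid work-up, methanol and the trimethylsilyl group to arrive at phenol 21.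

Step 9. The three hydroxyl groups may compete for sulfonylation, or ring closure may proceed through the propargylic oxygen. The fallback masks the propargylic hydroxyl before the lactone is opened. It sets out from 13 and returns at 17. Aldol 13 would be silylated (Et3SiCl, imidazole, DMF) to the triethylsilyl ether F4. LiBH4 in THF followed by K2CO3 in MeOH, as in step 8, should give first the C-silylated diol F5 (not isolated) and then the terminal alkyne diol F6, which has only one primary and one benzylic hydroxyl. TsCl in pyridine should then form the primary tosylate F7, which closes in the flask to the oxolane triethylsilyl ether F8. Pyridinium 4-methylbenzenesulfonate in MeOH at rt would remove the triethylsilyl group and leave the tert-butyldiphenylsilyl and aryl triisopropylsilyl ethers in place, giving 17.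

**Further compounds**
F0 | step 13 | none | none
F1 | step 11 | (E)-3-(phenylsulfanyl)-1-[(2R,3S,4R)-3-[(tert-butyldiphenylsilyloxy)methyl]-2-[4-(triisopropylsilyloxy)phenyl]oxolan-4-yl]prop-2-en-1-one | O=C(/C=C/Sc1ccccc1)[C@H]1CO[C@@H](c2ccc(O[Si](C(C)C)(C(C)C)C(C)C)cc2)[C@@H]1CO[Si](c1ccccc1)(c1ccccc1)C(C)(C)C
F2 | step 11 | (E)-3-(phenylsulfinyl)-1-[(2R,3S,4R)-3-[(tert-butyldiphenylsilyloxy)methyl]-2-[4-(triisopropylsilyloxy)phenyl]oxolan-4-yl]prop-2-en-1-one (sulfur epimers) | O=C(/C=C/S(=O)c1ccccc1)[C@H]1CO[C@@H](c2ccc(O[Si](C(C)C)(C(C)C)C(C)C)cc2)[C@@H]1CO[Si](c1ccccc1)(c1ccccc1)C(C)(C)C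
F3 | step 11 | [2-methoxy-6-(phenylsulfinyl)-4-(trimethylsilyloxy)cyclohex-3-en-1-yl][(2R,3S,4R)-3-[(tert-butyldiphenylsilyloxy)methyl]-2-[4-(triisopropylsilyloxy)phenyl]oxolan-4-yl]methanone (ring and sulfur epimers) | COC1C=C(O[Si](C)(C)C)CC(S(=O)c2ccccc2)C1C(=O)[C@H]1CO[C@@H](c2ccc(O[Si](C(C)C)(C(C)C)C(C)C)cc2)[C@@H]1CO[Si](c1ccccc1)(c1ccccc1)C(C)(C)C
F4 | step 9 | (3S,4S,5R)-4-[(tert-butyldiphenylsilyloxy)methyl]-3-[1-(triethylsilyloxy)-3-(trimethylsilyl)prop-2-yn-1-yl]-5-[4-(triisopropylsilyloxy)phenyl]oxolan-2-one (epimers at the silyloxy carbon) | C[Si](C)(C)C#CC(O[Si](CC)(CC)CC)[C@H]1C(=O)O[C@@H](c2ccc(O[Si](C(C)C)(C(C)C)C(C)C)cc2)[C@@H]1CO[Si](c1ccccc1)(c1ccccc1)C(C)(C)C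
F5 | step 9 | (1R,2S,3R)-2-[(tert-butyldiphenylsilyloxy)methyl]-3-(hydroxymethyl)-4-(triethylsilyloxy)-1-[4-(triisopropylsilyloxy)phenyl]-6-(trimethylsilyl)hex-5-yn-1-ol (C4 epimers) | C[Si](C)(C)C#CC(O[Si](CC)(CC)CC)[C@@H](CO)[C@@H](CO[Si](c1ccccc1)(c1ccccc1)C(C)(C)C)[C@@H](O)c1ccc(O[Si](C(C)C)(C(C)C)C(C)C)cc1
F6 | step 9 | (1R,2S,3R)-2-[(tert-butyldiphenylsilyloxy)methyl]-3-(hydroxymethyl)-4-(triethylsilyloxy)-1-[4-(triisopropylsilyloxy)phenyl]hex-5-yn-1-ol (C4 epimers) | C#CC(O[Si](CC)(CC)CC)[C@@H](CO)[C@@H](CO[Si](c1ccccc1)(c1ccccc1)C(C)(C)C)[C@@H](O)c1ccc(O[Si](C(C)C)(C(C)C)C(C)C)cc1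
F7 | step 9 | primary 4-methylbenzenesulfonate of F6 | C#CC(O[Si](CC)(CC)CC)[C@@H](COS(=O)(=O)c1ccc(C)cc1)[C@@H](CO[Si](c1ccccc1)(c1ccccc1)C(C)(C)C)[C@@H](O)c1ccc(O[Si](C(C)C)(C(C)C)C(C)C)cc1
F8 | step 9 | triethylsilyl ether of 17, (2R,3S,4R)-3-[(tert-butyldiphenylsilyloxy)methyl]-4-[1-(triethylsilyloxy)prop-2-yn-1-yl]-2-[4-(triisopropylsilyloxy)phenyl]oxolane | C#CC(O[Si](CC)(CC)CC)[C@H]1CO[C@@H](c2ccc(O[Si](C(C)C)(C(C)C)C(C)C)cc2)[C@@H]1CO[Si](c1ccccc1)(c1ccccc1)C(C)(C)C
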